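The chemist at this flask must say what E stands at after 3.0 d and whether a remedy pays.

| flask | X | Z | temperature | remark | time |
|---|---|---|---|---|---|
| Tuesday's | 20 mM | 50 mM | 40 °C | the very flask that is asked about, followed so far |  |
| Monday's | 20 mM | 100 mM | 25 °C | run made earlier |  |
| flask | 20 mM | 50.0 mM | 40 °C |  | 3.0 d |

- Tuesday's (time / h: E / %): 10.0: 18.6; 20.0: 23.3; 30.0: 24.9; 40.0: 26.4
- Monday's (time / h: E / %): 0.417: 0.4; 1.00: 0.5; 2.00: 1.1; 3.00: 2.6

(each reading ± 1 percentage point)

- birch: change nothing and wait 40 h more
- larch: at 3.0 d add Z, 100% of the amount charged, then wait 40 h
- cedar: at 3.0 d take out 90% of the D then present, then wait 40 h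
- alder: at 3.0 d raise the temperature by 10 K, then wait 40 h

- E, in percent of the X first charged, at 3.0 d
- the remedy with the largest gain of E, or "none" below 2 percentage points (birch / larch / cedar / alder / none)
- E present, in percent of the X first charged, after birch
- E present, in percent of the X first charged, after cedar

**Tuesday's readings.** In Tuesday's flask, which is the flask asked about, E flattens. We take the last reading, 26.4%, as the plateau. The gaps to it at the first two readings then give a time constant of 10.8 h, a figure that carries the scatter of the readings.

**Bench rule.** We count time constants: 3.0 d holds 6.64 of them. If the flask stops because its feed is used up, the share of the X charge still able to become E falls as exp(−t/τ). We call this share the feed left, and at 3.0 d it is 0.130%. In such a flask a remedy has the feed left to work with, and that is less than the margin of 2 percentage points.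

**The border.** The rule needs Z to stay near its charge, but this flask has 2.50 Z per X, so one Z per X would already take 40.0% of Z. The time constant is therefore rough. The readings also fit an equilibrium, so exhaustion is our commitment, not a proof. We expect E near 26.4% at 3.0 d, no gain from birch or cedar, and "none" as the answer to best.

**The forecast.** The forecast differs, with 27.5% now, 27.8% after birch, 39% after cedar and cedar as best, on the ground that “equilibrium fits simply”.

**The result.** This flask gives 25.9%, 24.6% after birch, 24.6% after cedar, and best is none.

    X + Z → L + D (k = 0.0310 /M/min, Ea = 57.0 kJ/mol)
    Z + L → E + D (k = 0.0950 /M/min, Ea = 57.0 kJ/mol)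
    Z + E → G + D (k = 9.40 × 10⁻⁴ /M/min, Ea = 81.0 kJ/mol)
    X + E → Q (k = 0.280 /M/min, Ea = 78.0 kJ/mol)
    E → J (k = 7.00 × 10⁻⁷ /min, Ea = 125 kJ/mol)
    (constants at 40 °C)

**What ran.** X, the limiting reagent, went to L and then to E while X + E → Q took E away: at 36.0 h X stood at 1.21%, E at 26.1% and Q at 70.0%, a Q holding two X. At 72.0 h, X and L together held 0.0362% of the charge, below the margin as the reckoned 0.130% was, and E was made, each step taken net, at 0.0976 of the rate at which it was used. The neighbour flask with 12 mM of X held 0.0163% of its charge as X and L at 72.0 h, with E at 36.8%.

The numbers in the tables were generated by integration with made-up constants; noise was put on by code.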